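Your vessel is closed and stirred, you want the target out of it, and the two flasks differ in one thing: ochre stays warm while amber is chilled partway through.

| setting | Wednesday's | Tuesday's | Thursday's | ochre | amber |
|---|---|---|---|---|---|
| substrate | 0.025 M | 0.038 M | 0.050 M | 0.050 M | 0.050 M |
| capture agent | 5 mM | 5 mM | 7.5 mM | 5.00 mM | 5.00 mM |
| temperature | −5 °C | 17 °C | −5 °C |  |  |
| remark | run made earlier | run made earlier | run made earlier | at 25 °C throughout | at 25 °C until 80 s, from then on at −15 °C |
| time |  |  |  | 4.0 min | 4.0 min |

| run | time / min | target / % | substrate / % |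
|---|---|---|---|
| Wednesday's | 1.33 | 0.5 | 95.2 |
| Wednesday's | 3.00 | 0 | 88.4 |
| Wednesday's | 6.00 | 0 | 77.7 |
| Wednesday's | 20.0 | 2.6 | 49.5 |
| Tuesday's | 0.333 | 0.1 | 77.9 |
| Tuesday's | 0.667 | 1.3 | 62.2 |
| Tuesday's | 1.50 | 3.2 | 38.5 |
| Tuesday's | 4.00 | 14.1 | 16.8 |
| Thursday's | 1.33 | 0.4 | 93.9 |
| Thursday's | 3.00 | 0.2 | 88.5 |
| Thursday's | 6.00 | 0.4 | 78.4 |
| Thursday's | 20.0 | 2.1 | 47.7 |

(scatter of a reading: 0.5 percentage points)

- the numbers in the tables scatter by 0.5 percentage points (one standard deviation)
- a reading or a percentage of target counts all its forms, free or not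

1. the winner by amount of target, in percent of the substrate charged; "neither" if no more than 2 percentage points parts them (ochre / amber / neither)
2. how much target is there at the end, in percent of the substrate charged: ochre
3. how much target is there at the end, in percent of the substrate charged: amber

Run it in slow motion, with every amount as a fraction of the charge.

1. The first instants. In Tuesday's run at 17 °C, substrate falls with a time constant near 1.33 min, yet target reads 0.1% at 0.333 min. This lag is an induction period: substrate is turning into something unseen before target appears.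

2. The middle. At 4.00 min, Tuesday's run holds 69.1% as neither substrate nor target, and that share stands unseen in the flask. Between its last two readings target climbs at 0.0436 min⁻¹, which I call the warm rate.

3. The cold. Define the cold creep, the fraction of the charge becoming target per minute in a chilled flask, as Wednesday's last target reading over its time: 0.00130 min⁻¹ at −5 °C. This reading is far smaller than the warm rate.

4. The end. Both flasks run alike for 80 s, and then 2.67 min remain. Amber is colder than Wednesday's run but has had a warm start, so I keep the creep unchanged, and amber adds 0.35 percentage points. Ochre is warmer than Tuesday's run, and I let it keep the warm rate, so by my reckoning ochre leads by about 11 points, more than the margin.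

The forecast names ochre, with ochre at 34% and amber at 10.5%, and of amber it says “about 10% forms by 80 s”. Its gap of 24 points is wider than mine.

The flask gives ochre 26.1% and amber 11.5%, so ochre wins.

    substrate → intermediate C (k = 0.0140 s⁻¹, Ea = 93.0 kJ mol⁻¹)
    substrate ⇌ intermediate A (K = 1.30, k = 0.0200 s⁻¹, Ea = 83.0 kJ mol⁻¹, ΔH = −9.00 kJ mol⁻¹)
    capture agent + intermediate C → trapped intermediate (k = 0.0370 M⁻¹ s⁻¹, Ea = 68.0 kJ mol⁻¹)
    intermediate B → target (k = 0.0210 s⁻¹, Ea = 73.0 kJ mol⁻¹)
    intermediate C ⇌ target (K = 0.590, k = 0.00740 s⁻¹, Ea = 80.0 kJ mol⁻¹, ΔH = −27.0 kJ mol⁻¹)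
    intermediate A ⇌ intermediate D (K = 43.0, k = 0.00240 s⁻¹, Ea = 87.0 kJ mol⁻¹, ΔH = 50.0 kJ mol⁻¹)
    intermediate A ⇌ intermediate B (K = 0.490, k = 0.00130 s⁻¹, Ea = 79.0 kJ mol⁻¹, ΔH = 0 kJ mol⁻¹)
    crystals ⇌ target, rate k8*(cs8 - [target]) while solid is left; crystals form when [target] > cs8 (solubility = 11.0 mM, k = 0.0530 s⁻¹)
    substrate → decomposition product (k = 6.70 × 10⁻⁶ s⁻¹, Ea = 97.0 kJ mol⁻¹)
    (constants at 25 °C)

The forecast's ochre stands 7.9 points too high, while its amber holds. Amber's target stands at 11.2% after 1.33 min, when its temperature changes. By 4.0 min amber holds 11.5%, and for that stretch the creep allowed 0.35 points. Now read amber later, at 6.0 min, with nothing else changed. The creep adds 0.26 points to amber's 11.5%, which gives 11.8%, and that later reading of amber stands at 11.7%.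

The earlier runs and the new flask are simulated with constants of no real substance, and the scatter is random.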